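The dusk run was charged at the flask's [acid], 0.020 M, so it shows directly what that acid does, though with twice the solid.

| flask | solid substrate | acid | scavenger | remark | time |
|---|---|---|---|---|---|
| summer | 0.20 M | 0.013 M | 0.20 M | run made earlier |  |
| winter | 0.20 M | 0.030 M | 0.20 M | run made earlier |  |
| dusk | 0.40 M | 0.020 M | 0.20 M | run made earlier |  |
| flask | 0.20 M | 0.0200 M | 0.200 M |  | 30 min |

| run | time / min | solid substrate / % | target / % |
|---|---|---|---|
| summer | 1.50 | 81.1 | 1.1 |
| summer | 5.00 | 51.7 | 9.7 |
| summer | 8.00 | 32.8 | 21.2 |
| summer | 12.0 | 10.4 | 38.0 |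
| summer | 20.0 | 0 | 69.4 |
| summer | 25.0 | 0.2 | 80.2 |
| winter | 1.50 | 82.2 | 2.6 |
| winter | 5.00 | 49.8 | 17.7 |
| winter | 8.00 | 27.4 | 35.6 |
| winter | 12.0 | 0.1 | 61.9 |
| winter | 20.0 | 0 | 90.4 |
| winter | 25.0 | 0.8 | 96.4 |
| dusk | 2.00 | 87.8 | 2.7 |
| dusk | 4.00 | 79.3 | 4.9 |
| dusk | 6.00 | 71.4 | 9.8 |
| dusk | 12.0 | 52.8 | 24.0 |
| dusk | 25.0 | 14.7 | 60.8 |

(readings scatter by 0.5 percentage points)

- acid is the free proton; pH is minus the decimal logarithm of its molar concentration
- given per volume of solution although it is solid: solid substrate
- the numbers in the tables scatter by 0.5 percentage points (one standard deviation)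
- at the start none of the solid substrate is in solution
- what has only dissolved of solid substrate counts as not reacted

- part of the solid substrate that has reacted (what has only dissolved counts as not reacted) at 30 min
- pH of the solution at 30 min

Call the pool what has left the solid and is not yet target, and define the drain constant as target formed per minute divided by the pool, a pseudo-first-order constant at fixed [acid]. Dusk from 12.0 min to 25.0 min reads 0.119 min⁻¹, with the pool nearly flat at 0.0954 M. Over the earlier span, from 6.00 min, the quotient reads 0.113 min⁻¹, so no loss of acid shows, and the flask's pH is reckoned here as that of its charge.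

The ladder for the flask then runs from the pool through the solid to the asked time. The pool's lifetime is 8.43 min. The solid lasts longer, to about 12.0 min, when winter's solid reads 0.1%, so the pool reaches its plateau first, 47.7% of the flask's charge. The asked 30 min lies far beyond, and the pool drains freely until then, leaving 5.63%. This reckoning gives 94.4%, slightly below the forecast.

The forecast gave 94.7% (from 92.5% to 96.5%) and pH 1.7 (from 1.66 to 1.76), on the ground that “the acid acts as a catalyst, or any acid formed is scavenged”.

The flask gives 94.3% reacted and pH 1.70.

    starting material + acid → weak acid + acid + target (k = 4.80 L mol⁻¹ min⁻¹)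
    weak acid ⇌ conjugate base + acid, settled at all times (K = 1.60 × 10⁻⁴ M)
    starting material → weak acid + target (k = 0.0260 min⁻¹)
    starting material + weak acid ⇌ idle adduct, settled at all times (K = 1.70 L mol⁻¹)
    weak acid + scavenger → scavenged by-product (k = 61.0 L mol⁻¹ min⁻¹)
    solid substrate ⇌ starting material, rate k6*(cs6 - [starting material]) while solid is left; crystals form when [starting material] > cs6 (solubility = 0.160 M, k = 0.170 min⁻¹)

From the flask's 35.3% of starting material at 15.0 min, the drain constant gives 5.92% at 30 min, and the flask holds 5.69%. The neighbour is charged with 0.34 M of solid substrate, and dusk had lost 0.341 M by 25.0 min, so the neighbour's solid is reckoned gone about then. The plateau, drained for the remaining 5.00 min, leaves 15.5% of the neighbour's charge, which makes 84.5% reacted. The neighbour gives 85.9% reacted, with 14.1% still starting material.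

The numbers in the tables come from a simulation for an exercise; the scatter is artificial.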